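## Structural features

The target is a labdane: a trans-fused decalin (ring A = C1–C5, C10; ring B = C5–C10) with a gem-dimethyl carbon C4, an angular methyl on quaternary C10, a trisubstituted C7=C8 alkene carrying C17, and an equatorial 2α-hydroxyl on ring A. C9 carries a five-carbon chain (C11–C15, methyl C16 on C13) whose primary oxygen at C15 is esterified with (Z)-p-coumaric acid. C5, C10 and C9 are contiguous stereocentres around the ring fusion, C2 stands 1,3 to C10 across C1, and C13 (S) sits alone in the chain with no relay from the ring. The fragile parts are the Z-enoate (isomerised to E by light, by nucleophiles and through its phenoxide), the free phenol, the ester link, and the Δ7 alkene, which acid moves to Δ8. The real difficulty is the quaternary C10 flanked by C5 and C9 in a trans-decalin, together with the independent C13 centre and the late, selective attachment of a Z-coumarate to C15 beside a free 2-hydroxyl. The key step uses the fact that ring B (C5–C10) with an oxygen at C8 and the gem-dimethyl carbon C4 on C5 is the six-membered ring plus the gem-dimethylcyclobutane of verbenone: the extra C4–C7 bond stores strain, and its cleavage gives the C4 cation that closes ring A onto a propargyl group on C10.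

## Logic of the disconnections

**23 ⇒ 20 + 22 (and 22 ⇒ 21).** The ester C15–O bond is cut first. The Z-enoate and the phenol survive none of the acid, base or reducing conditions used earlier, so they go on last; what remains is a diterpene diol and a C9 acid. The forward step must esterify only the primary C15 hydroxyl, leave the 2α-hydroxyl and the phenol free, and never activate the carboxyl carbon, so that the Z geometry is kept. 22 differs from 21 only in alkene geometry.

**20 ⇒ 19.** Both C–O single bonds are traced back to carbonyl groups: C2–OH to a ketone and C15–OH to a methyl ester. This removes a stereocentre and lets one dissolving-metal reduction serve both. The reduction must give the equatorial 2α-alcohol, which hydride reagents would not, because the β-face of C2 lies between the axial C19 and C20 methyls.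

**19 ⇒ 18 ⇒ 16.** The C8–C17 bond is cut, with the alkene position held by a C8 enol triflate that goes back to a C8 ketone. This removes the acid-sensitive alkene and leaves the C8 carbonyl that the key step needs. The forward step must enolise C7 of the C8 ketone, and not C9, the C1/C3 methylenes of the second ketone, or the ester.

**16 ⇒ 13 (key disconnection).** Ring A is opened at C3–C4 and, in the same operation, C4 is rejoined to C7, so the decalindione becomes a bicyclo[3.1.1]heptanone with a propargyl group on C10. This turns ring B, the gem-dimethyl carbon and the C5/C10 stereocentres into the framework of a cheap enantiopure terpene. Three demands follow for the forward step: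
- Only this cyclobutane bond may cleave, and the alkyne must capture the cation 6-endo to give a trans fusion.
- C9 must be inverted. In 13 the side chain is anti to the bridge (the 9-epi series, seen in 14 and 15), so equilibration next to the C8 ketone is a required part of the step.
- C15 is carried as a methyl ester and not as an ether. Lewis acids strong enough to open the cyclobutane also attack benzylic ethers, and an ether oxygen or arene could intercept the cation. The ester is inert to the acid, is not a nucleophile for the C4 cation, and shortens the side-chain synthesis; the price is that the final reduction must also take the ester to the alcohol.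

**13 ⇒ 12 ⇒ 11 ⇒ 9.** The alkyne is cut at C2≡C3 back to an aldehyde (C3 comes from a diazophosphonate), the aldehyde to a primary alcohol, and this to a vinyl group. The three-carbon terminator thus reduces to a vinyl group that a cuprate can deliver. The hydroboration must spare a hindered ketone and an ester.

**9 ⇒ 7 + 5.** The C9–C11 bond is cut, so the whole C11–C16 chain with its C13 centre arrives in one piece. The forward alkylation takes place at an enolate carbon next to a quaternary centre; its stereochemical sense is unimportant because C9 is reset later.

**7 ⇒ 6.** The C1–C10 bond is cut, leaving the enone of the starting terpene. The gem-dimethyl bridge must direct the incoming vinyl group to the opposite face, which fixes C10 with methyl syn to the future C4.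

**5 ⇒ 3 ⇒ 1.** The C11–iodine bond and the lactone C–O bond are traced to a half-ester whose stereocentre becomes C13. The ester arm of 1 must become C11/C12 and the acid arm C14/C15; reducing the ester and then opening the lactone at its O–CH2 carbon secures this.

## Other disconnections considered

**Alternative 1:** The cut runs through C5–C10 and C8–C9, opening both rings to the acyclic silyloxy triene A1, an (E)-3-methyl enoate tethered through C1–C4 to a 2-silyloxy diene. On heating, A1 should undergo an intramolecular Diels–Alder reaction to the drimane ester A2.
- In its favour: two rings, two C–C bonds and four centres (C5, C8, C9, C10) arise in one thermal step of a familiar type. The C9/C10 relationship is read from the enoate geometry, and no bicyclic chiral-pool material is needed.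
- Against it here: the dienophile is a β,β-disubstituted enoate that must form quaternary C10 next to a diene terminus bearing the neopentyl C4. Forcing conditions are likely, under which a silyloxy diene is prone to 1,5-hydrogen shifts. The trans fusion rests on an exo-tether transition state whose preference is usually modest, and the single stereocentre of A1 (C2) must relay all absolute configuration. The C8 centre is discarded when the Δ7 alkene is made, C7 must be deoxygenated, and the C12–C16 chain with C13 still has to be grown from C11.
- Comparison: on ring construction and mechanistic precedent Alternative 1 is the better, being a known pericyclic reaction against an untested cationic cascade. On control of C5 and C10 the chosen plan is better, since both come from a rigid bicyclic template. On step economy the chosen plan should be shorter, because A1 needs a long linear assembly and A2 needs chain elongation and redox changes.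

**Alternative 2:** The cut is C9–C10 only. Ring B opens to the monocyclic diene diacetate A3, a ring A with a tetrasubstituted C5=C10 alkene and a C2 acetate, carrying on C5 the chain with the (E)-C8=C9 alkene and the complete C11–C16 unit. FSO3H at low temperature should protonate C5, C9 should attack the C10 cation, and loss of a C7 proton should give the diacetate A4.
- In its favour: the whole carbon skeleton including C17 and Δ7 is reached at once. A4 is only acetate removal and one selective acylation from the target. Superacid closures of monocyclic precursors of this kind are a known reaction class, and ring A with its C2 oxygen can come from the chiral pool.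
- Against it here: C5, C9 and C10 are all created with the C2 acetate (1,3 to C10) as the only reference, so the face of protonation is weakly controlled and a diastereomeric decalin must be expected. The C2 acetate can participate at the C10 cation, proton loss can give Δ8(17) and Δ8 isomers beside Δ7, and A3 itself needs a stereodefined trisubstituted alkene and the union of two chiral pieces.
- Comparison: equal in what the key step builds (one C–C bond, one ring). Alternative 2 is better after the key step and in installing C17/Δ7 directly, and better in precedent. The chosen plan is better in stereocontrol at the ring fusion and C9. Overall length should be similar, because the saving after the key step is spent making A3.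

**Alternative 3:** The cuts are C9–C10 and C7–C8, with a temporary ester link from the C2 oxygen to C11. The precursor is the dienyl but-2-ynoate A5, which on heating should give the tricyclic dienyl lactone A6.
- In its favour: the tether delivers the dienophile to one face of C10 from the C2 oxygen, so the quaternary centre is set relative to C2 with certainty; on this point it equals the chosen plan by a different device. The alkynoate brings C8 with its methyl and C11, the reaction type is known, and A5 is small and quickly made, so it is better on access to the key-step precursor.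
- Against it here: ester-tethered cycloadditions are slow because the ester prefers its s-trans conformation, and the diene is tetrasubstituted at C10=C5 and twisted by the C4 gem-dimethyl group. A6 is a 5,8-diene: the Δ5 alkene must be reduced from the α-face to give the trans fusion, and the Δ8 alkene must be moved to Δ7 with creation of C9, neither of which the key step controls. The C12–C16 chain with C13 must then be built on C11.
- Comparison: better than the chosen plan on mechanistic precedent and precursor access, equal on relay of chirality to C10, and worse on what remains afterwards (C5, C9, alkene position, five-carbon chain). The total count should be clearly higher.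

Key step: step 8

Remark on the chemistry: the configuration at C9 in 9–15 (side chain anti to the gem-dimethyl bridge) is assigned from the expected sense of alkylation; it does not affect the outcome because step 8 equilibrates this centre.

Step 1
Reactants: 1 (R)-3-methylglutaric acid monomethyl ester
Product: 3 (S)-4-methyltetrahydro-2H-pyran-2-one, via hydroxy acid 2 (not isolated)
Conditions: NaH (1.0 equiv), THF, 0 °C; LiBH4 (1.5 equiv), 0 → 23 °C; then 2 M HCl, 23 °C
Reagents that add atoms: none
Why: LiBH4 reduces the methyl ester but not the carboxylate salt (chemoselective ester reduction), and acidification lactonises the δ-hydroxy acid; the stereocentre is untouched and the two arms stay distinct.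

Step 2
Reactants: 3 (S)-4-methyltetrahydro-2H-pyran-2-one
Product: 5 methyl (R)-5-iodo-3-methylpentanoate, via silyl ester 4 (not isolated)
Conditions: Me3SiI (1.3 equiv), CH2Cl2, 23 °C; then MeOH, 23 → 40 °C
Reagents that add atoms: iodotrimethylsilane C[Si](C)(C)I; methanol CO
Why: silylation of the lactone carbonyl and SN2 opening by iodide at the O–CH2 carbon give the ω-iodo silyl ester, which methanol and the hydrogen iodide formed convert into the methyl ester (known lactone to ω-iodo ester conversion).

Step 3
Reactants: 6 (1R,5R)-(+)-verbenone
Product: 7 (1R,4S,5S)-4-ethenyl-4,6,6-trimethylbicyclo[3.1.1]heptan-2-one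
Conditions: CH2=CHMgBr (1.5 equiv), CuBr·SMe2 (10 mol%), THF, −40 → 0 °C; aq. NH4Cl
Reagents that add atoms: vinylmagnesium bromide C=C[Mg]Br
Why: copper-catalysed conjugate addition of a Grignard reagent to the β,β-disubstituted enone; the vinyl group enters anti to the gem-dimethyl bridge, which sets the quaternary centre (labdane C10) with methyl syn to the bridge.

Step 4
Reactants: 7 (1R,4S,5S)-4-ethenyl-4,6,6-trimethylbicyclo[3.1.1]heptan-2-one; 5 methyl (R)-5-iodo-3-methylpentanoate
Product: 9 methyl (3S)-5-[(1R,3S,4S,5S)-4-ethenyl-4,6,6-trimethyl-2-oxobicyclo[3.1.1]heptan-3-yl]-3-methylpentanoate, via lithium enolate 8 (not isolated)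
Conditions: LiN(iPr)2 (1.1 equiv), THF, −78 °C; then 5 (1.3 equiv), DMPU, −78 → 0 °C
Reagents that add atoms: none
Why: ketone enolate alkylation with a primary iodide; only C3 can enolise (the other α-carbon is a bridgehead) and the electrophile should approach anti to the bridge (3S), a centre that step 8 resets in any case.

Step 5
Reactants: 9 methyl (3S)-5-[(1R,3S,4S,5S)-4-ethenyl-4,6,6-trimethyl-2-oxobicyclo[3.1.1]heptan-3-yl]-3-methylpentanoate
Product: 11 methyl (3S)-5-[(1R,3S,4S,5S)-4-(2-hydroxyethyl)-4,6,6-trimethyl-2-oxobicyclo[3.1.1]heptan-3-yl]-3-methylpentanoate, via alkylborane 10 (not isolated)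
Conditions: 9-BBN (1.5 equiv), THF, 0 → 23 °C; then NaBO3·4H2O, THF–H2O, 23 °C
Reagents that add atoms: sodium perborate tetrahydrate [Na+].[O-]OB=O.O.O.O.O
Why: anti-Markovnikov hydroboration–oxidation of the terminal alkene; 9-BBN should add to the vinyl group much faster than it reduces the hindered ketone and it leaves the ester alone, and perborate oxidises the borane without saponifying the ester.

Step 6
Reactants: 11 methyl (3S)-5-[(1R,3S,4S,5S)-4-(2-hydroxyethyl)-4,6,6-trimethyl-2-oxobicyclo[3.1.1]heptan-3-yl]-3-methylpentanoate
Product: 12 methyl (3S)-3-methyl-5-[(1R,3S,4S,5S)-4,6,6-trimethyl-2-oxo-4-(2-oxoethyl)bicyclo[3.1.1]heptan-3-yl]pentanoate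
Conditions: Dess–Martin periodinane (1.5 equiv), NaHCO3, CH2Cl2, 0 → 23 °C
Reagents that add atoms: none
Why: Dess–Martin oxidation of the primary alcohol to the aldehyde under buffered conditions; the aldehyde has no α-stereocentre, and any ketone reduced in step 5 would be re-oxidised here.

Step 7
Reactants: 12 methyl (3S)-3-methyl-5-[(1R,3S,4S,5S)-4,6,6-trimethyl-2-oxo-4-(2-oxoethyl)bicyclo[3.1.1]heptan-3-yl]pentanoate
Product: 13 methyl (3S)-3-methyl-5-[(1R,3S,4S,5S)-4,6,6-trimethyl-2-oxo-4-(prop-2-yn-1-yl)bicyclo[3.1.1]heptan-3-yl]pentanoate
Conditions: dimethyl (1-diazo-2-oxopropyl)phosphonate (1.5 equiv), K2CO3 (2.5 equiv), MeOH, 0 → 23 °C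
Reagents that add atoms: dimethyl (1-diazo-2-oxopropyl)phosphonate COP(=O)(OC)C(=[N+]=[N-])C(C)=O
Why: Ohira–Bestmann (Seyferth–Gilbert) homologation turns the aldehyde into the terminal alkyne with one added carbon; the hindered ketone should not react, the methyl ester matches the solvent, and epimerisation at C3 would be harmless.

Step 8
Reactants: 13 methyl (3S)-3-methyl-5-[(1R,3S,4S,5S)-4,6,6-trimethyl-2-oxo-4-(prop-2-yn-1-yl)bicyclo[3.1.1]heptan-3-yl]pentanoate
Product: 16 methyl (5S,9R,10S,13S)-2,8-dioxo-17-norlabdan-15-oate, via enol trifluoroacetate 14 (not isolated), via 9-epi-dione 15 (not isolated)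
Conditions: BF3·OEt2 (2.5 equiv), CF3CO2H–CH2Cl2 (1:4), 0.01 M, −20 → 23 °C; then NaOMe, MeOH, 23 °C
Reagents that add atoms: trifluoroacetic acid OC(=O)C(F)(F)F
Why: Proposed new method: BF3 (or a proton) on the C8 carbonyl polarises the strained cyclobutane bond C4–C7 (pinane C6–C1, α,β to the carbonyl), which should ionise with release of ring strain to the C7=C8 enol and the tertiary C4 cation on C5; the closest known reaction types are the Lewis-acid cleavage of nopinone-type ketones to cyclohexanone enol derivatives bearing a 2-substituted prop-2-yl group and the closure of a tertiary cation onto a terminal alkyne in CF3CO2H that ends as a cyclohexanone, and only their coupling in one flask on this substrate is new. Ring A closes 6-endo-dig: the terminal alkyne carbon C3 attacks C4 through a chair in which C1 on C10 and C4 on C5 are both equatorial on ring B, and because they are trans (the vinyl group entered anti to the bridge in step 3) the decalin is trans-fused with C5 and C10 inherited from 6. Endo closure is secured by the substrate, since exo attack through C2 would need a primary vinyl cation whereas endo attack gives the secondary vinyl cation at C2, which trifluoroacetate captures to give 14 while the C8 enol reverts to the ketone. Loss of a proton from the C4 cation (isopropenyl or isopropylidene) and its capture by trifluoroacetate are reversible in this medium and return to the same cation, and the C15 ester is neither nucleophilic nor acid-labile. NaOMe then cleaves the enol ester to 15 and equilibrates C9 through the C8 enolate, so the one stereocentre set here is under thermodynamic control, the side chain moving from axial to equatorial (9α-H) as in 8-oxo labdanes of the normal series. The step needs cleavage of this cyclobutane bond only (it alone gives a tertiary cation together with an enol) and cyclisation faster than a C5-to-C4 hydride shift that would erase C5; the chair closure of a pre-organised trans-diequatorial pair should win.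

Step 9
Reactants: 16 methyl (5S,9R,10S,13S)-2,8-dioxo-17-norlabdan-15-oate
Product: 18 methyl (5S,9R,10S,13S)-2-oxo-8-(trifluoromethanesulfonyloxy)-17-norlabd-7-en-15-oate, via potassium enolate 17 (not isolated)
Conditions: KN(SiMe3)2 (1.05 equiv), THF, −78 °C; then N-(5-chloro-2-pyridyl)bis(trifluoromethanesulfonimide) (1.1 equiv), −78 °C
Reagents that add atoms: N-(5-chloro-2-pyridyl)bis(trifluoromethanesulfonimide) FC(F)(F)S(=O)(=O)N(c1ccc(Cl)cn1)S(=O)(=O)C(F)(F)F
Why: kinetic enolate formation and O-triflation; the unhindered C7 methylene should be deprotonated faster than the tertiary C9–H, than the neopentyl C1 and C3 methylenes of the C2 ketone (compare the kinetic enolisation of 3,3-dimethylcyclohexanone away from the quaternary carbon) and than the less acidic ester, and triflation at −78 °C should precede enolate equilibration.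

Step 10
Reactants: 18 methyl (5S,9R,10S,13S)-2-oxo-8-(trifluoromethanesulfonyloxy)-17-norlabd-7-en-15-oate
Product: 19 methyl (5S,9S,10S,13S)-2-oxolabd-7-en-15-oate
Conditions: MeZnCl (2 equiv), Pd(PPh3)4 (5 mol%), THF, 23 → 50 °C
Reagents that add atoms: methylzinc chloride C[Zn]Cl
Why: Negishi coupling of the enol triflate at zerovalent palladium installs C17 and fixes the C7=C8 alkene; organozinc halides do not add to the ketone or the ester.

Step 11
Reactants: 19 methyl (5S,9S,10S,13S)-2-oxolabd-7-en-15-oate
Product: 20 (2S,5S,9S,10S,13S)-labd-7-ene-2,15-diol (labd-7-ene-2α,15-diol)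
Conditions: Li (excess), NH3(l)–THF, EtOH, −78 → −33 °C; NH4Cl
Reagents that add atoms: none
Why: dissolving-metal reduction; the C2 ketone should give the thermodynamically preferred equatorial 2α-alcohol (the β-face lies between the axial C19 and C20 methyls, the situation of an 11-oxo steroid), the ester is reduced to the primary alcohol (Bouveault–Blanc type), and the isolated trisubstituted alkene is inert.

Step 12
Reactants: 21 (E)-p-coumaric acid
Product: 22 (Z)-p-coumaric acid
Conditions: hν (365 nm), MeOH, 23 °C; chromatography in the dark, recovered 21 recycled
Reagents that add atoms: none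
Why: photochemical E to Z isomerisation of a cinnamic acid to a photostationary mixture, from which the Z acid is separated.

Step 13
Reactants: 20 (2S,5S,9S,10S,13S)-labd-7-ene-2,15-diol; 22 (Z)-p-coumaric acid
Product: 23 (2S,5S,9S,10S,13S)-2-hydroxylabd-7-en-15-yl (2Z)-3-(4-hydroxyphenyl)prop-2-enoate (CNP0301213.1)
Conditions: PPh3 (1.3 equiv), DIAD (1.3 equiv), 22 (1.5 equiv), THF, 0 °C, dark
Reagents that add atoms: none
Why: Mitsunobu esterification; only the primary C15 alcohol is activated (the 2α-hydroxyl is secondary with its rear face blocked by two axial methyls), the carboxylic acid reacts in preference to the far less acidic phenol, and because the carboxyl carbon is never activated the Z geometry should be retained.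

## Compound list

1 | (R)-3-methylglutaric acid monomethyl ester | COC(=O)C[C@H](C)CC(=O)O | starting material
2 | (S)-5-hydroxy-3-methylpentanoic acid (hydroxy acid) | OCC[C@H](C)CC(=O)O | intermediate
3 | (S)-4-methyltetrahydro-2H-pyran-2-one | C[C@H]1CCOC(=O)C1 | intermediate
4 | trimethylsilyl (R)-5-iodo-3-methylpentanoate (silyl ester) | ICC[C@H](C)CC(=O)O[Si](C)(C)C | intermediate
5 | methyl (R)-5-iodo-3-methylpentanoate | ICC[C@H](C)CC(=O)OC | intermediate
6 | (1R,5R)-(+)-verbenone | O=C1C=C(C)[C@H]2C[C@@H]1C2(C)C | starting material
7 | (1R,4S,5S)-4-ethenyl-4,6,6-trimethylbicyclo[3.1.1]heptan-2-one (vinyl anti to the gem-dimethyl bridge) | O=C1C[C@@](C)(C=C)[C@H]2C[C@@H]1C2(C)C | intermediate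
8 | lithium C2–C3 enolate of 7 | [Li]OC1=C[C@@](C)(C=C)[C@H]2C[C@@H]1C2(C)C | intermediate
9 | methyl (3S)-5-[(1R,3S,4S,5S)-4-ethenyl-4,6,6-trimethyl-2-oxobicyclo[3.1.1]heptan-3-yl]-3-methylpentanoate | O=C1[C@@H](CC[C@H](C)CC(=O)OC)[C@@](C)(C=C)[C@H]2C[C@@H]1C2(C)C | intermediate
10 | alkylborane: 9 with the vinyl group converted to 2-(9-borabicyclo[3.3.1]nonan-9-yl)ethyl | O=C1[C@@H](CC[C@H](C)CC(=O)OC)[C@@](C)(CCB3C4CCCC3CCC4)[C@H]2C[C@@H]1C2(C)C | intermediate
11 | methyl (3S)-5-[(1R,3S,4S,5S)-4-(2-hydroxyethyl)-4,6,6-trimethyl-2-oxobicyclo[3.1.1]heptan-3-yl]-3-methylpentanoate | O=C1[C@@H](CC[C@H](C)CC(=O)OC)[C@@](C)(CCO)[C@H]2C[C@@H]1C2(C)C | intermediate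
12 | methyl (3S)-3-methyl-5-[(1R,3S,4S,5S)-4,6,6-trimethyl-2-oxo-4-(2-oxoethyl)bicyclo[3.1.1]heptan-3-yl]pentanoate | O=C1[C@@H](CC[C@H](C)CC(=O)OC)[C@@](C)(CC=O)[C@H]2C[C@@H]1C2(C)C | intermediate
13 | methyl (3S)-3-methyl-5-[(1R,3S,4S,5S)-4,6,6-trimethyl-2-oxo-4-(prop-2-yn-1-yl)bicyclo[3.1.1]heptan-3-yl]pentanoate (key-step precursor) | O=C1[C@@H](CC[C@H](C)CC(=O)OC)[C@@](C)(CC#C)[C@H]2C[C@@H]1C2(C)C | intermediate
14 | methyl (13S)-8-oxo-2-(trifluoroacetoxy)-17-nor-9-epi-labd-2-en-15-oate (5α-H, 10β-methyl, side chain on C9 α) | O=C1CC[C@H]2C(C)(C)C=C(OC(=O)C(F)(F)F)C[C@]2(C)[C@@H]1CC[C@H](C)CC(=O)OC | intermediate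
15 | methyl (13S)-2,8-dioxo-17-nor-9-epi-labdan-15-oate | O=C1CC[C@H]2C(C)(C)CC(=O)C[C@]2(C)[C@@H]1CC[C@H](C)CC(=O)OC | intermediate
16 | methyl (5S,9R,10S,13S)-2,8-dioxo-17-norlabdan-15-oate (key-step product) | O=C1CC[C@H]2C(C)(C)CC(=O)C[C@]2(C)[C@H]1CC[C@H](C)CC(=O)OC | intermediate
17 | potassium C7–C8 enolate of 16 | [K]OC1=CC[C@H]2C(C)(C)CC(=O)C[C@]2(C)[C@H]1CC[C@H](C)CC(=O)OC | intermediate
18 | methyl (5S,9R,10S,13S)-2-oxo-8-(trifluoromethanesulfonyloxy)-17-norlabd-7-en-15-oate | FC(F)(F)S(=O)(=O)OC1=CC[C@H]2C(C)(C)CC(=O)C[C@]2(C)[C@H]1CC[C@H](C)CC(=O)OC | intermediate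
19 | methyl (5S,9S,10S,13S)-2-oxolabd-7-en-15-oate | CC1=CC[C@H]2C(C)(C)CC(=O)C[C@]2(C)[C@H]1CC[C@H](C)CC(=O)OC | intermediate
20 | (2S,5S,9S,10S,13S)-labd-7-ene-2,15-diol (labd-7-ene-2α,15-diol) | CC1=CC[C@H]2C(C)(C)C[C@H](O)C[C@]2(C)[C@H]1CC[C@H](C)CCO | intermediate
21 | (E)-p-coumaric acid | OC(=O)/C=C/c1ccc(O)cc1 | starting material
22 | (Z)-p-coumaric acid | OC(=O)/C=C\c1ccc(O)cc1 | intermediate
23 | (2S,5S,9S,10S,13S)-2-hydroxylabd-7-en-15-yl (2Z)-3-(4-hydroxyphenyl)prop-2-enoate (CNP0301213.1) | CC1=CC[C@H]2C(C)(C)C[C@H](O)C[C@]2(C)[C@H]1CC[C@H](C)CCOC(=O)/C=C\c1ccc(O)cc1 | target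

## Step count and least certain steps

Total: 13 steps. Longest linear sequence: 11 steps (1 → 3 → 5 → 9 → 11 → 12 → 13 → 16 → 18 → 19 → 20 → 23; steps 1, 2, 4–11 and 13).

**Step 8 (key step, proposed new method).**
- Most likely failure: the C4 cation is diverted before ring closure, by proton loss to an alkene that does not re-enter, by a hydride shift from C5 that erases that centre, or by simple acid hydration of the alkyne to a methyl ketone. A terminal alkyne is a weak nucleophile and must form a bent vinyl cation, so it may not keep pace with these paths. Incomplete cyclobutane cleavage is the other risk.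
- Fallback (known reactions, two stages): from 13, BF3·OEt2 with Zn(OAc)2 in Ac2O, the established opening of nopinone-type ketones, should give the ring-opened diacetate F1 (C7=C8 enol acetate, tertiary acetate on C4, alkyne intact). Ionising the tertiary acetate in HCO2H or CF3CO2H then closes ring A onto the alkyne, a known cation–alkyne cyclisation. NaOMe in MeOH cleaves the enol esters and equilibrates C9, which returns the sequence to 16.

**Step 4 (alkylation).**
- Most likely failure: slow SN2 attack at an enolate carbon next to a quaternary centre, so that proton exchange and elimination of hydrogen iodide from 5 compete.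
- Fallback: from 7, condensation with Me2NNH2 gives the N,N-dimethylhydrazone F2. Its lithium aza-enolate (LiN(iPr)2, THF, 0 °C), a stronger carbon nucleophile than the ketone enolate, is alkylated by 5 to the hydrazone F3. Hydrolysis with aqueous CuCl2 returns to 9.

**Step 9 (selective enol triflate).**
- Most likely failure: insufficient site selectivity between the two ketones, or enolate equilibration before triflation, leading to triflation on ring A.
- Fallback: from 16, pyrrolidine should condense only at C2, because an enamine at the α-branched C8 ketone next to quaternary C10 is strongly disfavoured. This gives the enamine F4 (drawn as the C2=C3 isomer; the position of the enamine double bond is immaterial). With C2 masked, KN(SiMe3)2 and the triflimide give the enamine triflate F5. Hydrolysis of the enamine with aqueous AcOH/NaOAc at work-up rejoins the route at 18.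

**Step 11 (double reduction).**
- Most likely failure: incomplete or diverted reduction of the ester (ammonolysis or stopping short) while the ketone is reduced cleanly.
- Fallback: from 19, LiOH in THF–H2O gives the keto acid F6. Li in NH3 reduces only the ketone of the carboxylate salt, giving the 2α-hydroxy acid F7. LiAlH4 then reduces the acid and returns to 20.

**Step 13 (Mitsunobu esterification).**
- Most likely failure: Z to E isomerisation of the enoate by reversible phosphine addition, or competing O-alkylation of the phenol.
- Fallback: from 20, carbodiimide esterification of the primary hydroxyl with (diphenoxyphosphoryl)acetic acid gives the phosphonoacetate F8. A Z-selective Horner–Wadsworth–Emmons olefination (diaryl phosphonate variant; NaI, DBU, THF, −78 → 0 °C) with 4-(tert-butyldimethylsilyloxy)benzaldehyde builds the alkene on the ester and gives the silyl-protected Z-coumarate F9. Buffered fluoride (Bu4NF/AcOH, 0 °C) removes the silyl group and returns to 23.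

## Further compounds

F1 | step 8 | ring-opened diacetate: cyclohexenyl enol acetate (C7=C8) with 2-acetoxyprop-2-yl on C5, methyl and propargyl on C10, side chain on C9; C5, C9, C10 as in 13 | CC(=O)OC1=CC[C@@H](C(C)(C)OC(C)=O)[C@](C)(CC#C)[C@@H]1CC[C@H](C)CC(=O)OC
F2 | step 4 | N,N-dimethylhydrazone of 7 | CN(C)/N=C1\C[C@@](C)(C=C)[C@H]2C[C@@H]1C2(C)C
F3 | step 4 | N,N-dimethylhydrazone of 9 | CN(C)/N=C1\[C@@H](CC[C@H](C)CC(=O)OC)[C@@](C)(C=C)[C@H]2C[C@@H]1C2(C)C
F4 | step 9 | C2 pyrrolidine enamine of 16 (C2=C3) | O=C1CC[C@H]2C(C)(C)C=C(N3CCCC3)C[C@]2(C)[C@H]1CC[C@H](C)CC(=O)OC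
F5 | step 9 | C2 pyrrolidine enamine of 18 | FC(F)(F)S(=O)(=O)OC1=CC[C@H]2C(C)(C)C=C(N3CCCC3)C[C@]2(C)[C@H]1CC[C@H](C)CC(=O)OC
F6 | step 11 | (5S,9S,10S,13S)-2-oxolabd-7-en-15-oic acid | CC1=CC[C@H]2C(C)(C)CC(=O)C[C@]2(C)[C@H]1CC[C@H](C)CC(=O)O
F7 | step 11 | (2S,5S,9S,10S,13S)-2-hydroxylabd-7-en-15-oic acid | CC1=CC[C@H]2C(C)(C)C[C@H](O)C[C@]2(C)[C@H]1CC[C@H](C)CC(=O)O
F8 | step 13 | 2α-hydroxylabd-7-en-15-yl (diphenoxyphosphoryl)acetate | CC1=CC[C@H]2C(C)(C)C[C@H](O)C[C@]2(C)[C@H]1CC[C@H](C)CCOC(=O)CP(=O)(Oc1ccccc1)Oc1ccccc1
F9 | step 13 | 2α-hydroxylabd-7-en-15-yl (2Z)-3-[4-(tert-butyldimethylsilyloxy)phenyl]prop-2-enoate | CC1=CC[C@H]2C(C)(C)C[C@H](O)C[C@]2(C)[C@H]1CC[C@H](C)CCOC(=O)/C=C\c1ccc(O[Si](C)(C)C(C)(C)C)cc1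
A1 | alternative 1 | acyclic silyloxy triene: methyl (E)-3-methyl enoate tethered to an (E,Z)-2-(triethylsilyloxy)diene, C2 OTBS configured as in the target | COC(=O)/C=C(\C)C[C@@H](O[Si](C)(C)C(C)(C)C)CC(C)(C)/C=C/C(O[Si](CC)(CC)CC)=C/C
A2 | alternative 1 | methyl 2α-(tert-butyldimethylsilyloxy)-7-(triethylsilyloxy)drim-6-en-11-oate | C[C@H]1C(O[Si](CC)(CC)CC)=C[C@H]2C(C)(C)C[C@H](O[Si](C)(C)C(C)(C)C)C[C@]2(C)[C@H]1C(=O)OC
A3 | alternative 2 | (8E,13S)-9,10-secolabda-5(10),8-diene-2α,15-diyl diacetate | CC1=C(CC/C(C)=C/CC[C@H](C)CCOC(C)=O)C(C)(C)C[C@H](OC(C)=O)C1
A4 | alternative 2 | labd-7-ene-2α,15-diyl diacetate | CC1=CC[C@H]2C(C)(C)C[C@H](OC(C)=O)C[C@]2(C)[C@H]1CC[C@H](C)CCOC(C)=O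
A5 | alternative 3 | 3,5,5-trimethyl-4-vinylcyclohex-3-en-1-yl but-2-ynoate, carbinol centre configured as C2 of the target | CC#CC(=O)O[C@@H]1CC(C)=C(C=C)C(C)(C)C1
A6 | alternative 3 | drima-5,8-dien-11,2α-olide | CC1=C2C(=O)O[C@@H]3C[C@@]2(C)C(=CC1)C(C)(C)C3
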